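**Retrosynthetic overview**
1. Feature: ring A (C4a, C5, C6, C7, C8, C8a) carries oxygen on C5, C7 and C8a (O1) and the ketone carbon C4 on C4a. It is an acylphloroglucinol, the aromatised fold of a linear 3,5,7-trioxo ester.
2. Late stage: the O-benzyl and O-silyl groups come off, and ring C is opened at C2 (one carbon from DMF dimethyl acetal) to a 2,4,6-trihydroxyphenyl benzyl ketone.
3. Key disconnection: C4a–C5, which unfolds ring A to methyl 8-aryl-3,5,7-trioxooctanoate (chain C6 = C4a, chain C1 = C5, chain C7 = C4, chain C8 = C3).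
4. Chain: cut at C6–C7 into the trianion of methyl 3,5-dioxohexanoate and the ring B arylacetic Weinreb amide. The ester end is present from the start, because carboxylating the polyanion of a 1-arylheptane-2,4,6-trione would go to the more acidic benzylic end.
5. Ring B is bought as 2-bromoisovanillin (Br to side chain, CHO to OH, then OH-directed bromination to the CH2CO arm). Ring order: B (given), A (step 11), C (step 12). The target has no stereocentre.

Key step: step 11

Assumption: 2-bromo-3-hydroxy-4-methoxybenzaldehyde (the monobromide of isovanillin), dehydroacetic acid, 2-methylbut-3-en-2-ol and the THF solution of BrZnCH2CO2Et are taken as catalogue items, and β-polycarbonyl compounds are drawn as keto tautomers although they are largely enolised.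

Step 1
Reactants: 1 2-methylbut-3-en-2-ol
Product: 2 tert-butyl(dimethyl)[(2-methylbut-3-en-2-yl)oxy]silane
Conditions: TBSOTf, 2,6-lutidine, CH2Cl2, 0 °C to rt
Reagents that add atoms: tert-butyldimethylsilyl triflate, CC(C)(C)[Si](C)(C)OS(=O)(=O)C(F)(F)F
Why: O-silylation with a silyl triflate is the standard way to cap a hindered tertiary alcohol, and the lutidine buffer keeps the allylic C–O bond from ionising.

Step 2
Reactants: 3 2-bromo-3-hydroxy-4-methoxybenzaldehyde
Product: 4 3-(benzyloxy)-2-bromo-4-methoxybenzaldehyde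
Conditions: BnBr, K2CO3, DMF, rt
Reagents that add atoms: benzyl bromide, BrCc1ccccc1
Why: Williamson ether synthesis on the acidic phenol, to which the aldehyde and the aryl bromide are inert.

Step 3
Reactants: 2 tert-butyl(dimethyl)[(2-methylbut-3-en-2-yl)oxy]silane; 4 3-(benzyloxy)-2-bromo-4-methoxybenzaldehyde
Product: 6 3-(benzyloxy)-2-{3-[(tert-butyldimethylsilyl)oxy]-3-methylbutyl}-4-methoxybenzaldehyde, via B-alkyl-9-BBN borane 5 (not isolated)
Conditions: 2 (1.5 equiv), 9-BBN (1.4 equiv), THF, 0 °C to rt; then 4, Pd(dppf)Cl2 (5 mol %), aq K3PO4, DMF, 60 °C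
Reagents that add atoms: 9-borabicyclo[3.3.1]nonane, B1C2CCCC1CCC2 (its boron cage stands only in 5; 6 keeps one hydrogen of it)
Why: Hydroboration puts boron on the terminal carbon because the inner alkene carbon sits next to a quaternary centre, and the B-alkyl Suzuki–Miyaura coupling that follows is helped by the ortho formyl group, which speeds oxidative addition, and by the wide-bite dppf ligand, which favours reductive elimination over β-hydride loss.

Step 4
Reactants: 6 3-(benzyloxy)-2-{3-[(tert-butyldimethylsilyl)oxy]-3-methylbutyl}-4-methoxybenzaldehyde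
Product: 8 3-(benzyloxy)-2-{3-[(tert-butyldimethylsilyl)oxy]-3-methylbutyl}-4-methoxyphenol, via aryl formate 7 (not isolated)
Conditions: mCPBA, CH2Cl2, 0 °C to rt; then K2CO3 (cat.), MeOH, rt
Reagents that add atoms: 3-chloroperoxybenzoic acid, OOC(=O)c1cccc(Cl)c1
Why: Baeyer–Villiger oxidation, in which the aryl group migrates in preference to hydrogen because the para methoxy group makes it electron-rich, followed by base-catalysed methanolysis of the aryl formate, conditions that leave the benzyl and silyl ethers alone.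

Step 5
Reactants: 8 3-(benzyloxy)-2-{3-[(tert-butyldimethylsilyl)oxy]-3-methylbutyl}-4-methoxyphenol
Product: 9 3-(benzyloxy)-6-bromo-2-{3-[(tert-butyldimethylsilyl)oxy]-3-methylbutyl}-4-methoxyphenol
Conditions: NBS (1.0 equiv), CH2Cl2, −20 to 0 °C, dark
Reagents that add atoms: N-bromosuccinimide, O=C1CCC(=O)N1Br
Why: Electrophilic aromatic bromination steered by the free hydroxyl, whose para position (OMe) and one ortho position (side chain) are occupied, so that only C6 is open, and NBS gives no HBr that could harm the silyl ether.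

Step 6
Reactants: 9 3-(benzyloxy)-6-bromo-2-{3-[(tert-butyldimethylsilyl)oxy]-3-methylbutyl}-4-methoxyphenol
Product: 10 2,4-bis(benzyloxy)-1-bromo-3-{3-[(tert-butyldimethylsilyl)oxy]-3-methylbutyl}-5-methoxybenzene
Conditions: BnBr, K2CO3, DMF, 50 °C
Reagents that add atoms: benzyl bromide, BrCc1ccccc1
Why: Williamson ether synthesis, run after the bromination so that the phenol could first serve as the directing group.

Step 7
Reactants: 10 2,4-bis(benzyloxy)-1-bromo-3-{3-[(tert-butyldimethylsilyl)oxy]-3-methylbutyl}-5-methoxybenzene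
Product: 11 ethyl 2-(2,4-bis(benzyloxy)-3-{3-[(tert-butyldimethylsilyl)oxy]-3-methylbutyl}-5-methoxyphenyl)acetate
Conditions: BrZnCH2CO2Et (2 equiv), Pd2(dba)3 (2.5 mol %), XPhos (10 mol %), THF, 65 °C
Reagents that add atoms: (2-ethoxy-2-oxoethyl)zinc bromide, CCOC(=O)C[Zn]Br
Why: Negishi-type α-arylation of a Reformatsky reagent, whose nearly neutral zinc enolate couples with electron-rich aryl bromides under bulky electron-rich phosphine catalysis without touching the ethers or causing double arylation.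

Step 8
Reactants: 11 ethyl 2-(2,4-bis(benzyloxy)-3-{3-[(tert-butyldimethylsilyl)oxy]-3-methylbutyl}-5-methoxyphenyl)acetate
Product: 12 2-(2,4-bis(benzyloxy)-3-{3-[(tert-butyldimethylsilyl)oxy]-3-methylbutyl}-5-methoxyphenyl)-N-methoxy-N-methylacetamide
Conditions: AlMe3 (3 equiv), MeNH(OMe)·HCl (3 equiv), CH2Cl2, 0 °C to rt
Reagents that add atoms: N,O-dimethylhydroxylamine hydrochloride, CNOC.Cl
Why: Aluminium amide aminolysis of an ester (Weinreb amidation), a weakly basic reagent that converts the C–H acidic arylacetate without enolising it.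

Step 9
Reactants: 13 dehydroacetic acid (3-acetyl-4-hydroxy-6-methyl-2H-pyran-2-one)
Product: 14 methyl 3,5-dioxohexanoate
Conditions: Mg(OMe)2, MeOH, reflux; then aq HCl, 0 °C
Reagents that add atoms: magnesium methoxide, [Mg+2].[O-]C.[O-]C; methanol, CO
Why: Methoxide opens the pyranone lactone and a retro-Claisen cleavage then removes the acetyl group from the doubly activated C3, while magnesium chelation shields the resulting 3,5-dioxo ester from further cleavage.

Step 10
Reactants: 14 methyl 3,5-dioxohexanoate; 12 2-(2,4-bis(benzyloxy)-3-{3-[(tert-butyldimethylsilyl)oxy]-3-methylbutyl}-5-methoxyphenyl)-N-methoxy-N-methylacetamide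
Product: 17 methyl 8-(2,4-bis(benzyloxy)-3-{3-[(tert-butyldimethylsilyl)oxy]-3-methylbutyl}-5-methoxyphenyl)-3,5,7-trioxooctanoate, via trilithium trianion 15 (not isolated), via tetrahedral lithium adduct 16 (not isolated)
Conditions: 14 (2 equiv), LiN(iPr)2 (3.0 equiv per 14), THF, −78 to 0 °C; 12 (1 equiv), −78 to −20 °C; AcOH, −78 °C; rapid chromatography, used at once
Reagents that add atoms: none
Why: Terminal C-acylation of a 1,3,5-tricarbonyl trianion, in which the last-formed and most basic C6 carbanion attacks and the Weinreb amide holds the adduct as lithium chelate 16 until the quench, so that neither over-addition nor quenching of the trianion by the acidic product can occur.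

Step 11
Reactants: 17 methyl 8-(2,4-bis(benzyloxy)-3-{3-[(tert-butyldimethylsilyl)oxy]-3-methylbutyl}-5-methoxyphenyl)-3,5,7-trioxooctanoate
Product: 18 2-(2,4-bis(benzyloxy)-3-{3-[(tert-butyldimethylsilyl)oxy]-3-methylbutyl}-5-methoxyphenyl)-1-(2,4,6-trihydroxyphenyl)ethan-1-one
Conditions: Mg(OMe)2 (5 equiv), dry MeOH, reflux, Ar; then cold 1 M HCl
Reagents that add atoms: none
Why: Mg(OMe)2 turns 17 into its fully enolised magnesium chelate, the C6 carbanion (flanked by C5 and C7) adds to the C1 ester carbonyl, and loss of methoxide with tautomerisation gives phloroglucinol 18, the new C6–C1 bond being C4a–C5 of the target. The closest known reaction type is the base-mediated intramolecular Claisen (Dieckmann-type) cyclisation of 3,5,7-trioxo esters, and of the pyranones related to them, to acylphloroglucinols in methanolic Mg(OMe)2. Ring A closes 6-exo-trig at the ester carbonyl, with the enolate double bond either inside (C5=C6) or outside (C6=C7) the new ring, both modes being allowed for a six-membered ring, and no stereocentre is formed. The step needs the Claisen mode to beat the two aldol closures (C2 onto C7, which would give a resorcylate, and benzylic C8 onto C3) and O-acylation to a 4-hydroxy-2-pyranone. Excess base keeps C3, C5 and C7 as chelated enolates so that no ketone carbonyl is left as an electrophile, C7 is further shielded by the ortho-benzyloxy arylmethyl group, water is excluded so that the ester is not saponified, the methyl ester matches the methoxide so that exchange is degenerate, and pyranone formation is reversible under methoxide whereas aromatisation to the phloroglucinolate is not. Because 18 is symmetric about the C4a–C7 axis, either ortho hydroxyl can close ring C later.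

Step 12
Reactants: 18 2-(2,4-bis(benzyloxy)-3-{3-[(tert-butyldimethylsilyl)oxy]-3-methylbutyl}-5-methoxyphenyl)-1-(2,4,6-trihydroxyphenyl)ethan-1-one
Product: 20 3-(2,4-bis(benzyloxy)-3-{3-[(tert-butyldimethylsilyl)oxy]-3-methylbutyl}-5-methoxyphenyl)-5,7-dihydroxy-4H-chromen-4-one, via enaminone 19 (not isolated)
Conditions: Me2NCH(OMe)2 (2.5 equiv), THF, 60 °C
Reagents that add atoms: N,N-dimethylformamide dimethyl acetal, COC(OC)N(C)C
Why: Enaminone formation at the doubly activated benzylic CH2 followed by conjugate addition–elimination of an ortho hydroxyl (loss of dimethylamine) is the standard deoxybenzoin-to-isoflavone closure, the two ortho hydroxyls are equivalent, and the small excess of acetal at moderate temperature keeps phenol O-methylation down.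

Step 13
Reactants: 20 3-(2,4-bis(benzyloxy)-3-{3-[(tert-butyldimethylsilyl)oxy]-3-methylbutyl}-5-methoxyphenyl)-5,7-dihydroxy-4H-chromen-4-one
Product: 21 3-[2,4-bis(benzyloxy)-3-(3-hydroxy-3-methylbutyl)-5-methoxyphenyl]-5,7-dihydroxy-4H-chromen-4-one
Conditions: HF·pyridine, pyridine, THF, 0 °C to rt
Reagents that add atoms: none
Why: Fluoride-driven cleavage of the Si–O bond, done while both oxygens ortho to the side chain are still benzylated so that the liberated tertiary alcohol cannot close onto ring B as a 2,2-dimethylchroman.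

Step 14
Reactants: 21 3-[2,4-bis(benzyloxy)-3-(3-hydroxy-3-methylbutyl)-5-methoxyphenyl]-5,7-dihydroxy-4H-chromen-4-one
Product: 22 3-[2,4-dihydroxy-3-(3-hydroxy-3-methylbutyl)-5-methoxyphenyl]-5,7-dihydroxy-4H-chromen-4-one (CNP0277410.0)
Conditions: H2 (1 atm), Pd/C (10 wt %), EtOAc–MeOH, rt
Reagents that add atoms: none
Why: Catalytic hydrogenolysis of aryl benzyl ethers under neutral conditions, which avoids the acid that would ionise the tertiary alcohol and is stopped after two equivalents of H2 to spare the C2–C3 double bond.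

**Compound list**
1 | 2-methylbut-3-en-2-ol | C=CC(C)(C)O | starting material
2 | tert-butyl(dimethyl)[(2-methylbut-3-en-2-yl)oxy]silane | C=CC(C)(C)O[Si](C)(C)C(C)(C)C | intermediate
3 | 2-bromo-3-hydroxy-4-methoxybenzaldehyde | COc1ccc(C=O)c(Br)c1O | starting material
4 | 3-(benzyloxy)-2-bromo-4-methoxybenzaldehyde | COc1ccc(C=O)c(Br)c1OCc1ccccc1 | intermediate
5 | 9-{3-[(tert-butyldimethylsilyl)oxy]-3-methylbutyl}-9-borabicyclo[3.3.1]nonane | CC(C)(CCB1C2CCCC1CCC2)O[Si](C)(C)C(C)(C)C | intermediate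
6 | 3-(benzyloxy)-2-{3-[(tert-butyldimethylsilyl)oxy]-3-methylbutyl}-4-methoxybenzaldehyde | COc1ccc(C=O)c(CCC(C)(C)O[Si](C)(C)C(C)(C)C)c1OCc1ccccc1 | intermediate
7 | 3-(benzyloxy)-2-{3-[(tert-butyldimethylsilyl)oxy]-3-methylbutyl}-4-methoxyphenyl formate | COc1ccc(OC=O)c(CCC(C)(C)O[Si](C)(C)C(C)(C)C)c1OCc1ccccc1 | intermediate
8 | 3-(benzyloxy)-2-{3-[(tert-butyldimethylsilyl)oxy]-3-methylbutyl}-4-methoxyphenol | COc1ccc(O)c(CCC(C)(C)O[Si](C)(C)C(C)(C)C)c1OCc1ccccc1 | intermediate
9 | 3-(benzyloxy)-6-bromo-2-{3-[(tert-butyldimethylsilyl)oxy]-3-methylbutyl}-4-methoxyphenol | COc1cc(Br)c(O)c(CCC(C)(C)O[Si](C)(C)C(C)(C)C)c1OCc1ccccc1 | intermediate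
10 | 2,4-bis(benzyloxy)-1-bromo-3-{3-[(tert-butyldimethylsilyl)oxy]-3-methylbutyl}-5-methoxybenzene | COc1cc(Br)c(OCc2ccccc2)c(CCC(C)(C)O[Si](C)(C)C(C)(C)C)c1OCc1ccccc1 | intermediate
11 | ethyl 2-(2,4-bis(benzyloxy)-3-{3-[(tert-butyldimethylsilyl)oxy]-3-methylbutyl}-5-methoxyphenyl)acetate | CCOC(=O)Cc1cc(OC)c(OCc2ccccc2)c(CCC(C)(C)O[Si](C)(C)C(C)(C)C)c1OCc1ccccc1 | intermediate
12 | 2-(2,4-bis(benzyloxy)-3-{3-[(tert-butyldimethylsilyl)oxy]-3-methylbutyl}-5-methoxyphenyl)-N-methoxy-N-methylacetamide | CON(C)C(=O)Cc1cc(OC)c(OCc2ccccc2)c(CCC(C)(C)O[Si](C)(C)C(C)(C)C)c1OCc1ccccc1 | intermediate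
13 | dehydroacetic acid (3-acetyl-4-hydroxy-6-methyl-2H-pyran-2-one) | CC(=O)C1=C(O)C=C(C)OC1=O | starting material
14 | methyl 3,5-dioxohexanoate | COC(=O)CC(=O)CC(C)=O | intermediate
15 | trilithium trianion of methyl 3,5-dioxohexanoate (tris-enolate form) | [Li+].[Li+].[Li+].C=C([O-])C=C([O-])C=C([O-])OC | intermediate
16 | trilithium tetrahedral adduct of 15 to 12 (racemic at the carbinolamine carbon, enolate geometry not fixed) | [Li+].[Li+].[Li+].COC([O-])=CC([O-])=CC(=O)CC([O-])(Cc1cc(OC)c(OCc2ccccc2)c(CCC(C)(C)O[Si](C)(C)C(C)(C)C)c1OCc1ccccc1)N(C)OC | intermediate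
17 | methyl 8-(2,4-bis(benzyloxy)-3-{3-[(tert-butyldimethylsilyl)oxy]-3-methylbutyl}-5-methoxyphenyl)-3,5,7-trioxooctanoate | COC(=O)CC(=O)CC(=O)CC(=O)Cc1cc(OC)c(OCc2ccccc2)c(CCC(C)(C)O[Si](C)(C)C(C)(C)C)c1OCc1ccccc1 | intermediate
18 | 2-(2,4-bis(benzyloxy)-3-{3-[(tert-butyldimethylsilyl)oxy]-3-methylbutyl}-5-methoxyphenyl)-1-(2,4,6-trihydroxyphenyl)ethan-1-one | O=C(Cc1cc(OC)c(OCc2ccccc2)c(CCC(C)(C)O[Si](C)(C)C(C)(C)C)c1OCc1ccccc1)c1c(O)cc(O)cc1O | intermediate
19 | 2-(2,4-bis(benzyloxy)-3-{3-[(tert-butyldimethylsilyl)oxy]-3-methylbutyl}-5-methoxyphenyl)-3-(dimethylamino)-1-(2,4,6-trihydroxyphenyl)prop-2-en-1-one (alkene geometry not fixed) | CN(C)C=C(C(=O)c1c(O)cc(O)cc1O)c1cc(OC)c(OCc2ccccc2)c(CCC(C)(C)O[Si](C)(C)C(C)(C)C)c1OCc1ccccc1 | intermediate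
20 | 3-(2,4-bis(benzyloxy)-3-{3-[(tert-butyldimethylsilyl)oxy]-3-methylbutyl}-5-methoxyphenyl)-5,7-dihydroxy-4H-chromen-4-one | COc1cc(-c2coc3cc(O)cc(O)c3c2=O)c(OCc2ccccc2)c(CCC(C)(C)O[Si](C)(C)C(C)(C)C)c1OCc1ccccc1 | intermediate
21 | 3-[2,4-bis(benzyloxy)-3-(3-hydroxy-3-methylbutyl)-5-methoxyphenyl]-5,7-dihydroxy-4H-chromen-4-one | COc1cc(-c2coc3cc(O)cc(O)c3c2=O)c(OCc2ccccc2)c(CCC(C)(C)O)c1OCc1ccccc1 | intermediate
22 | 3-[2,4-dihydroxy-3-(3-hydroxy-3-methylbutyl)-5-methoxyphenyl]-5,7-dihydroxy-4H-chromen-4-one (CNP0277410.0) | COc1cc(-c2coc3cc(O)cc(O)c3c2=O)c(O)c(CCC(C)(C)O)c1O | target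

**Total step count:** 14
**Longest linear sequence:** 12 (from 3: steps 2 to 8, then 10 to 14)

**Steps most likely to fail**

Step 11.
- What may go wrong: aldol folding (C2 onto C7, or C8 onto C3) may outrun the Claisen closure, or methoxide may cut the chain by retro-Claisen cleavage.
- Fallback: it sets out from 12 and comes back at 21, and it joins a ready-made ring A to the arylacetyl unit instead of folding a chain.
- Phloroglucinol would be protected with MOMCl and i-Pr2NEt as 1,3,5-tris(methoxymethoxy)benzene F1.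
- n-BuLi in THF at 0 °C would then lithiate F1 between two acetal oxygens to 2,4,6-tris(methoxymethoxy)phenyllithium F2.
- Addition of F2 to Weinreb amide 12 at −78 °C should give 2-(2,4-bis(benzyloxy)-3-{3-[(tert-butyldimethylsilyl)oxy]-3-methylbutyl}-5-methoxyphenyl)-1-[2,4,6-tris(methoxymethoxy)phenyl]ethan-1-one F3.
- HCl in MeOH at 40 °C should strip the three acetals and the silyl ether, the ring B benzyl ethers blocking chroman formation. This gives 2-[2,4-bis(benzyloxy)-3-(3-hydroxy-3-methylbutyl)-5-methoxyphenyl]-1-(2,4,6-trihydroxyphenyl)ethan-1-one F4.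
- DMF dimethyl acetal in THF at 60 °C then leads through 2-[2,4-bis(benzyloxy)-3-(3-hydroxy-3-methylbutyl)-5-methoxyphenyl]-3-(dimethylamino)-1-(2,4,6-trihydroxyphenyl)prop-2-en-1-one F5 to 21.

Step 10.
- What may go wrong: proton transfer from the benzylic CH2 of the amide to the trianion may compete with C-acylation, and the triketo ester may cyclise early during work-up or chromatography.
- Fallback: it sets out from 12 and comes back at 17, and it replaces acylation by aldol addition and oxidation.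
- i-Bu2AlH in THF at −78 °C would reduce 12 to 2-(2,4-bis(benzyloxy)-3-{3-[(tert-butyldimethylsilyl)oxy]-3-methylbutyl}-5-methoxyphenyl)acetaldehyde F6.
- Trianion 15 should add to F6 at −78 °C, where carbonyl addition is much faster than enolisation. The product is racemic methyl 8-(2,4-bis(benzyloxy)-3-{3-[(tert-butyldimethylsilyl)oxy]-3-methylbutyl}-5-methoxyphenyl)-7-hydroxy-3,5-dioxooctanoate F7.
- 2-Iodoxybenzoic acid in EtOAc at 75 °C, a neutral oxidant suited to β-hydroxy ketones, should then give 17.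

Step 3.
- What may go wrong: transmetalation may be slow at the palladium aryl flanked by two ortho groups, which would lead to protodebromination or β-hydride loss, and leftover borane may reduce the aldehyde.
- Fallback: it sets out from 4 and comes back at 6, and it brings the side chain in as an alkyne.
- Sonogashira coupling of 4 with 2-methylbut-3-yn-2-ol (PdCl2(PPh3)2, CuI, Et3N, 60 °C) should give 3-(benzyloxy)-2-(3-hydroxy-3-methylbut-1-yn-1-yl)-4-methoxybenzaldehyde F8.
- TBSOTf and 2,6-lutidine would convert F8 into 3-(benzyloxy)-2-{3-[(tert-butyldimethylsilyl)oxy]-3-methylbut-1-yn-1-yl}-4-methoxybenzaldehyde F9.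
- Hydrogenation over Pd/C poisoned with Ph2S (H2 1 atm, EtOAc, rt) should saturate the triple bond while sparing the aryl aldehyde and the benzyl ether, giving 6.

**Further compounds**
F1 | step 11 | 1,3,5-tris(methoxymethoxy)benzene | COCOc1cc(OCOC)cc(OCOC)c1
F2 | step 11 | 2,4,6-tris(methoxymethoxy)phenyllithium | [Li]c1c(OCOC)cc(OCOC)cc1OCOC
F3 | step 11 | 2-(2,4-bis(benzyloxy)-3-{3-[(tert-butyldimethylsilyl)oxy]-3-methylbutyl}-5-methoxyphenyl)-1-[2,4,6-tris(methoxymethoxy)phenyl]ethan-1-one | COCOc1cc(OCOC)c(C(=O)Cc2cc(OC)c(OCc3ccccc3)c(CCC(C)(C)O[Si](C)(C)C(C)(C)C)c2OCc2ccccc2)c(OCOC)c1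
F4 | step 11 | 2-[2,4-bis(benzyloxy)-3-(3-hydroxy-3-methylbutyl)-5-methoxyphenyl]-1-(2,4,6-trihydroxyphenyl)ethan-1-one | O=C(Cc1cc(OC)c(OCc2ccccc2)c(CCC(C)(C)O)c1OCc1ccccc1)c1c(O)cc(O)cc1O
F5 | step 11 | 2-[2,4-bis(benzyloxy)-3-(3-hydroxy-3-methylbutyl)-5-methoxyphenyl]-3-(dimethylamino)-1-(2,4,6-trihydroxyphenyl)prop-2-en-1-one | CN(C)C=C(C(=O)c1c(O)cc(O)cc1O)c1cc(OC)c(OCc2ccccc2)c(CCC(C)(C)O)c1OCc1ccccc1
F6 | step 10 | 2-(2,4-bis(benzyloxy)-3-{3-[(tert-butyldimethylsilyl)oxy]-3-methylbutyl}-5-methoxyphenyl)acetaldehyde | O=CCc1cc(OC)c(OCc2ccccc2)c(CCC(C)(C)O[Si](C)(C)C(C)(C)C)c1OCc1ccccc1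
F7 | step 10 | methyl 8-(2,4-bis(benzyloxy)-3-{3-[(tert-butyldimethylsilyl)oxy]-3-methylbutyl}-5-methoxyphenyl)-7-hydroxy-3,5-dioxooctanoate (racemic) | COC(=O)CC(=O)CC(=O)CC(O)Cc1cc(OC)c(OCc2ccccc2)c(CCC(C)(C)O[Si](C)(C)C(C)(C)C)c1OCc1ccccc1
F8 | step 3 | 3-(benzyloxy)-2-(3-hydroxy-3-methylbut-1-yn-1-yl)-4-methoxybenzaldehyde | COc1ccc(C=O)c(C#CC(C)(C)O)c1OCc1ccccc1
F9 | step 3 | 3-(benzyloxy)-2-{3-[(tert-butyldimethylsilyl)oxy]-3-methylbut-1-yn-1-yl}-4-methoxybenzaldehyde | COc1ccc(C=O)c(C#CC(C)(C)O[Si](C)(C)C(C)(C)C)c1OCc1ccccc1
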